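The readings were generated by integration with made-up constants; the scatter is artificial.

The vessel was a closed, stirred flask at constant volume and temperature, with D charged as a solid and none of it in solution at the start, so I read the solid as a feed and asked what the charge changes.

| flask | D | remark | time |
|---|---|---|---|
| winter | 5.6 mM | run made earlier |  |
| summer | 21 mM | run made earlier |  |
| spring | 88 mM | run made earlier |  |
| north-west | 40 mM |  | 1.0 h |
| south-east | 5.0 mM |  | 1.0 h |
| south-west | 10 mM |  | 1.0 h |
| north-east | 20 mM |  | 1.0 h |
| south | 80 mM |  | 1.0 h |

| run | time / min | Z / % | D / % |
|---|---|---|---|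
| winter | 12.0 | 0 | 67 |
| winter | 25.0 | 7 | 43 |
| winter | 40.0 | 10 | 22 |
| winter | 50.0 | 22 | 11 |
| winter | 60.0 | 26 | 1 |
| summer | 5.00 | 0 | 100 |
| summer | 10.0 | 2 | 92 |
| summer | 15.0 | 0 | 90 |
| summer | 30.0 | 0 | 84 |
| summer | 60.0 | 8 | 71 |
| spring | 5.00 | 0 | 100 |
| spring | 15.0 | 0 | 97 |
| spring | 30.0 | 0 | 96 |
| spring | 40.0 | 2 | 95 |
| spring | 60.0 | 5 | 96 |

(standard deviation of a reading: 2 percentage points)

* the flasks put in order of amount of Z, in percent of the D charged, best first, at 1.0 h (north-west / south-east / south-west / north-east / south)
* the same order at 4.0 h (north-west / south-east / south-west / north-east / south)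
* the amount of Z, in percent of the D charged of the flask you put first, at 1.0 h
* the amount of Z, in percent of the D charged of the flask you put last, at 1.0 h

- in percentages every species weighs as the D in it: one Z counts as two
- the analysis behind the earlier runs scatters by 2 percentage points, standard deviation
- at the start none of D is in solution
- what has only dissolved of D counts as not reacted
- a reading or a percentage of Z counts all its forms, free or not

I reckoned in millimolar rather than percent. By 60.0 min the winter run had lost 5.54 mM of D, the summer run 6.09 mM and the spring run 3.52 mM, though the charges differed far more than these losses. I therefore took, as a rough average over the hour, a loss of D that is zero-order in the charge, of about 0.102 mM/min.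

Z trailed that loss, so I assumed the same trailing curve in each flask and defined the hourly dose m, the millimolar of D standing as Z at 1.0 h, whatever [D] was charged. Percent Z is then m/[D].

The readings give 1.46 mM, 1.68 mM and 4.40 mM, but the same 2 percentage points weighs 15.7 times as many millimolar in spring as in winter. I took winter's value, m = 1.46 mM. That gave 29.1% for south-east and 1.82% for south, with percent falling as the charge rises.

The weak link was south-east, whose charge lasts 49.3 min at this rate, less than the hour, so the reckoned loss ends before the hour there. But winter's solid also stood at 1% by the hour, and m was read from that run, so I kept the figure. By 4.0 h the same average rate reckons to 24.5 mM, more than the north-east charge, and I left that order to the dose rule no longer.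

The forecast gave south-east > south-west > north-east > north-west > south at 1.0 h, south-east > south-west > north-east > north-west > south at 4.0 h, with 28% and 2.5%, holding that “percent Z scales as 1/loading”.

The flask gave 29.0% in south-east and 1.92% in south, in the order south-east > south-west > north-east > north-west > south. South-east's D stood at 0% at 1.00 h, and at 4.0 h the order was south-west > south-east > north-east > north-west > south, with south-west at 76.2% above south-east at 69.1%. Multiplied back, south held 1.53 mM of its D as Z, beside m of 1.46 mM.

    2 X ⇌ Z (K = 1600 /M, k = 0.0220 /M/s)
    D ⇌ X, rate k2*(cs2 - [X]) while solid is left; crystals form when [X] > cs2 (solubility = 6.30 mM, k = 4.70 × 10⁻⁴ /s)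
    G ⇌ Z, rate k3*(cs3 - [Z]) while solid is left; crystals form when [Z] > cs3 (solubility = 12.0 mM, k = 0.00490 /s)

Here X is dissolved D and G is crystalline Z. For the south flask with 20 mM of D, m gives 7.30%; the computed flask gives 7.67%.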